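**Plan**

- The target, 5,7-dihydroxy-2-pentacosylchromone, is achiral with no configured double bond, so no stereocontrol is needed.
- Enabling feature: C2, C3 and C4 of the pyranone ring form a three-carbon unit oxygenated at both ends, between the phloroglucinol ring (at C4a) and the n-C25 chain (at C2). This is the pattern of a 1,3-diketone, which a 3-aryl-5-alkylisoxazole holds in masked form.
- Retrosynthetic cuts, in order: O1–C2 (cyclodehydration of an o-hydroxyaryl 1,3-diketone); the diketone back to the isoxazole (N–O bond); C3–C4 together with the C2–O bond (nitrile oxide plus terminal alkyne); the alkyne terminus (one-carbon homologation of the C26 aldehyde).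
- Forward: aldehyde to oxime to isolable nitrile oxide; C26 alcohol to aldehyde to C27 alkyne; the (3+2) cycloaddition closes the isoxazole ring first; the methyl ethers are removed on the robust isoxazole; N–O hydrogenolysis and aqueous acid close the pyranone ring last.

Key step: step 5

Remark: oxime 2 is drawn as the E isomer and enaminone 10 as the hydrogen-bonded Z isomer; neither geometry survives into the target.

**Step 1**
Reactants: 1 2,4,6-trimethoxybenzaldehyde
Product: 2 (E)-2,4,6-trimethoxybenzaldehyde oxime
Conditions: NH2OH·HCl, NaOAc, EtOH/H2O, 70 °C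
Reagents that add atoms: hydroxylamine hydrochloride, NO.Cl
Why: Oxime formation by condensation of the aldehyde with hydroxylamine under acetate buffer is reliable even for di-ortho-substituted benzaldehydes, and nothing else in 1 reacts.

**Step 2**
Reactants: 2 (E)-2,4,6-trimethoxybenzaldehyde oxime
Product: 3 2,4,6-trimethoxybenzonitrile oxide
Conditions: PhI(OAc)2 (1.05 equiv), TFA (cat.), MeOH, 0 °C; cold work-up, crystallisation
Reagents that add atoms: none
Why: Dehydrogenation of an aldoxime to the nitrile oxide by trivalent iodine (ligand exchange at the oxime oxygen, then loss of iodobenzene and acetic acid) uses no electrophilic halogen that could substitute the activated ring, and the two flanking methoxy groups shield the CNO carbon so that this dipole should not dimerise and can be crystallised and stored cold.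

**Step 3**
Reactants: 4 1-hexacosanol
Product: 5 hexacosanal
Conditions: TEMPO (10 mol %), PhI(OAc)2 (1.1 equiv), CH2Cl2, 35 °C
Reagents that add atoms: none
Why: TEMPO-catalysed oxidation with PhI(OAc)2 as terminal oxidant (oxoammonium mechanism) stops at the aldehyde for primary alcohols, and warm CH2Cl2 keeps the waxy substrate in solution.

**Step 4**
Reactants: 5 hexacosanal; 6 dimethyl (1-diazo-2-oxopropyl)phosphonate
Product: 7 1-heptacosyne
Conditions: K2CO3, MeOH/THF 1:1, 25 to 40 °C
Reagents that add atoms: dimethyl (1-diazo-2-oxopropyl)phosphonate 6, CC(=O)C(=[N+]=[N-])P(=O)(OC)OC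
Why: Ohira–Bestmann variant of the Seyferth–Gilbert homologation, in which methanolysis of 6 releases the diazomethylphosphonate anion, this olefinates the aldehyde to a diazoalkene, and loss of N2 with 1,2-hydrogen shift gives the terminal alkyne under base mild enough for an enolisable aliphatic aldehyde, THF being added for solubility.

**Step 5**
Reactants: 3 2,4,6-trimethoxybenzonitrile oxide; 7 1-heptacosyne
Product: 8 5-pentacosyl-3-(2,4,6-trimethoxyphenyl)isoxazole
Conditions: PhMe, 80 °C, 36 h, 3 (1.3 equiv) added in three portions
Reagents that add atoms: none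
Why: This is a Huisgen nitrile oxide–alkyne cycloaddition, a concerted but asynchronous thermal (3+2) process in which the dipole carbon bonds to the terminal alkyne carbon (the future C3–C4 bond) while the dipole oxygen bonds to the chain-bearing alkyne carbon (the C2–O bond), all atoms of both partners ending in 8. The closest known reaction type is the addition of mesitonitrile oxide and related di-ortho-substituted aryl nitrile oxides to terminal alkyl- and arylacetylenes to give 3-aryl-5-substituted isoxazoles. The isoxazole ring is closed intermolecularly by this two-bond (3+2) annulation, with C, N and O from 3 and two carbons from 7, and it is aromatic as formed, so no oxidation step follows. No stereocentre is created. The step needs 3-aryl-5-alkyl regioselectivity, so that the arene sits on the future C4, and chemoselectivity over loss of the dipole. The first is secured because the unsubstituted alkyne terminus is both the less hindered carbon and the one with the larger HOMO coefficient, a preference the bulky di-ortho-substituted aryl reinforces; the second because the two ortho methoxy groups block furoxan formation and 80 °C stays below the nitrile oxide-to-isocyanate rearrangement.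

**Step 6**
Reactants: 8 5-pentacosyl-3-(2,4,6-trimethoxyphenyl)isoxazole
Product: 9 2-(5-pentacosylisoxazol-3-yl)benzene-1,3,5-triol
Conditions: BBr3 (6 equiv), CH2Cl2, 0 °C to reflux; then ice-water, under Ar
Reagents that add atoms: none
Why: BBr3 cleavage of aryl methyl ethers (boron complexation at oxygen, then bromide attack at methyl) is standard, the aromatic isoxazole and the saturated chain are inert to it, and removing the ethers at this stage spares the later acyl-phloroglucinol intermediates any forcing acid.

**Step 7**
Reactants: 9 2-(5-pentacosylisoxazol-3-yl)benzene-1,3,5-triol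
Product: 12 5,7-dihydroxy-2-pentacosyl-4H-chromen-4-one, via trihydroxyphenyl enaminone 10 (not isolated), via trihydroxyphenyl diketone 11 (not isolated)
Conditions: H2 (1 atm), Raney Ni, THF/EtOH, 40 °C; filter under Ar; then 2 M aq HCl, 70 °C
Reagents that add atoms: water, O
Why: Hydrogenolysis of the weak isoxazole N–O bond over Raney Ni is the classical unmasking to a β-amino enone, aqueous acid hydrolyses this vinylogous amide to the o-hydroxyaryl 1,3-diketone (the C4 carbonyl oxygen coming from water), and the phenol oxygen then adds 6-exo-trig to the chain-side ketone with loss of water (chromone cyclodehydration), which is the only ring a phenol oxygen can reach and, the two ortho hydroxyls being equivalent, should give a single product.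

**Compound list**

1 | 2,4,6-trimethoxybenzaldehyde | COc1cc(OC)c(C=O)c(OC)c1 | starting material
2 | (E)-2,4,6-trimethoxybenzaldehyde oxime | COc1cc(OC)c(/C=N/O)c(OC)c1 | intermediate
3 | 2,4,6-trimethoxybenzonitrile oxide | COc1cc(OC)c(C#[N+][O-])c(OC)c1 | intermediate
4 | 1-hexacosanol | CCCCCCCCCCCCCCCCCCCCCCCCCCO | starting material
5 | hexacosanal | CCCCCCCCCCCCCCCCCCCCCCCCCC=O | intermediate
6 | dimethyl (1-diazo-2-oxopropyl)phosphonate | CC(=O)C(=[N+]=[N-])P(=O)(OC)OC | starting material
7 | 1-heptacosyne | CCCCCCCCCCCCCCCCCCCCCCCCCC#C | intermediate
8 | 5-pentacosyl-3-(2,4,6-trimethoxyphenyl)isoxazole | CCCCCCCCCCCCCCCCCCCCCCCCCc1cc(-c2c(OC)cc(OC)cc2OC)no1 | intermediate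
9 | 2-(5-pentacosylisoxazol-3-yl)benzene-1,3,5-triol | CCCCCCCCCCCCCCCCCCCCCCCCCc1cc(-c2c(O)cc(O)cc2O)no1 | intermediate
10 | (Z)-1-amino-1-(2,4,6-trihydroxyphenyl)octacos-1-en-3-one | CCCCCCCCCCCCCCCCCCCCCCCCCC(=O)/C=C(\N)c1c(O)cc(O)cc1O | intermediate
11 | 1-(2,4,6-trihydroxyphenyl)octacosane-1,3-dione | CCCCCCCCCCCCCCCCCCCCCCCCCC(=O)CC(=O)c1c(O)cc(O)cc1O | intermediate
12 | 5,7-dihydroxy-2-pentacosyl-4H-chromen-4-one | CCCCCCCCCCCCCCCCCCCCCCCCCc1cc(=O)c2c(O)cc(O)cc2o1 | target

**Step count**

Total: 7 steps. Longest linear sequence: 5 steps (steps 3, 4, 5, 6, 7 from 4; equally steps 1, 2, 5, 6, 7 from 1).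

**Steps most likely to fail**

Step 5. The hindered dipole and the unactivated alkyne may combine only on long heating, during which the nitrile oxide can rearrange to the isocyanate or dimerise, and some 3,4-regioisomer may form. The fallback changes the dipolarophile to the terminal alkene and restores aromaticity afterwards. Setting out from 5, Wittig methylenation (Ph3PCH3Br, KOtBu, THF) should give 1-heptacosene F1. Monosubstituted alkenes add nitrile oxides several times faster than the corresponding alkynes and almost only in the 5-substituted sense. Nitrile oxide 3 and F1 (PhMe, 60 °C) should therefore give racemic 5-pentacosyl-3-(2,4,6-trimethoxyphenyl)-4,5-dihydroisoxazole F2. Dehydrogenation of the isoxazoline with activated MnO2 in refluxing toluene erases the stereocentre and returns the route at 8.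

Step 6. Ether cleavage may stall after one or two methyl groups, since the 4-methoxy group has no neighbouring donor to assist, or the electron-rich triol may oxidise during work-up. The fallback reverses the order and uses protic acid on the unmasked chain. Setting out from 8, hydrogenolysis (H2, Raney Ni, THF/EtOH) should give (Z)-1-amino-1-(2,4,6-trimethoxyphenyl)octacos-1-en-3-one F3. Aqueous HCl in THF should hydrolyse it to 1-(2,4,6-trimethoxyphenyl)octacosane-1,3-dione F4. Refluxing 48% HBr in AcOH should then cleave the three ethers and cyclodehydrate, in the manner of the classical flavone syntheses from 2,4,6-trimethoxyphenyl 1,3-diketones, returning the route at 12.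

Step 7. Hydrogenolysis may be incomplete because the di-ortho-hydroxyaryl group hinders adsorption on the catalyst, the enaminone double bond may be over-reduced, or the free triphenol may oxidise over the basic catalyst. The fallback masks the phenols and cleaves the N–O bond in solution with a stoichiometric metal carbonyl. Setting out from 9, Ac2O in pyridine should give 2-(5-pentacosylisoxazol-3-yl)benzene-1,3,5-triyl triacetate F5. Mo(CO)6 (zerovalent molybdenum) in wet MeCN at reflux inserts into the N–O bond without any hydrogenation of C=C and should give (Z)-2-(1-amino-3-oxooctacos-1-en-1-yl)benzene-1,3,5-triyl triacetate F6. 2 M aqueous HCl in THF at 70 °C should then remove the acetates, hydrolyse the enaminone and close the pyranone ring, returning the route at 12.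

**Further compounds**

F1 | step 5 | 1-heptacosene | CCCCCCCCCCCCCCCCCCCCCCCCCC=C
F2 | step 5 | racemic 5-pentacosyl-3-(2,4,6-trimethoxyphenyl)-4,5-dihydroisoxazole | CCCCCCCCCCCCCCCCCCCCCCCCCC1CC(c2c(OC)cc(OC)cc2OC)=NO1
F3 | step 6 | (Z)-1-amino-1-(2,4,6-trimethoxyphenyl)octacos-1-en-3-one | CCCCCCCCCCCCCCCCCCCCCCCCCC(=O)/C=C(\N)c1c(OC)cc(OC)cc1OC
F4 | step 6 | 1-(2,4,6-trimethoxyphenyl)octacosane-1,3-dione | CCCCCCCCCCCCCCCCCCCCCCCCCC(=O)CC(=O)c1c(OC)cc(OC)cc1OC
F5 | step 7 | 2-(5-pentacosylisoxazol-3-yl)benzene-1,3,5-triyl triacetate | CCCCCCCCCCCCCCCCCCCCCCCCCc1cc(-c2c(OC(C)=O)cc(OC(C)=O)cc2OC(C)=O)no1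
F6 | step 7 | (Z)-2-(1-amino-3-oxooctacos-1-en-1-yl)benzene-1,3,5-triyl triacetate | CCCCCCCCCCCCCCCCCCCCCCCCCC(=O)/C=C(\N)c1c(OC(C)=O)cc(OC(C)=O)cc1OC(C)=O
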